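60.5% of target is what the amber run holds at 40.0 h, from 1.5 equiv of reagent; the violet run holds 93.4% at 40.0 h, from 2.8 equiv.

the same everywhere: starting material 0.80 M; free catalyst 0.057 mol%; added ligand 1.1 mM

| charge | reagent | second substrate | temperature | remark | time |
|---|---|---|---|---|---|
| amber | 1.5 equiv | 1 equiv | 20 °C | run made earlier |  |
| violet | 2.8 equiv | 1 equiv | 31 °C | run made earlier |  |
| alder | 2.50 equiv | 1.00 equiv | 25 °C |  | 2.5 d |
| cedar | 1.20 equiv | 1.00 equiv | 25 °C |  | 2.5 d |

| run | time / h | target / % | starting material / % |
|---|---|---|---|
| amber | 8.00 | 40.7 | 59.3 |
| amber | 15.0 | 50.5 | 48.3 |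
| amber | 20.0 | 54.7 | 46.9 |
| amber | 30.0 | 59.2 | 42.0 |
| amber | 40.0 | 60.5 | 40.0 |
| violet | 3.00 | 66.0 | 32.6 |
| violet | 8.00 | 86.4 | 15.6 |
| violet | 15.0 | 91.1 | 8.5 |
| violet | 25.0 | 92.7 | 5.8 |
| violet | 30.0 | 92.9 | 7.9 |
| violet | 40.0 | 93.4 | 5.8 |

(standard deviation of a reading: 1 percentage point)

* the winner by amount of target, in percent of the starting material charged; "neither" if no more than 2 percentage points parts them (alder / cedar / neither)
* how much target is there at the end, in percent of the starting material charged: alder
* how much target is there at the end, in percent of the starting material charged: cedar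



The bench rule here is a budget. Assume that reagent serves both starting material and second substrate, one equivalent per molecule, so that the two together ask for two equivalents. The supply ratio ρ is reagent charged over that demand, and in the amber run it is 0.750. Below a ρ of one, with second substrate held at one equivalent, reagent should be the limiting reagent, and target should be a steady share of it. The amber run gives 0.403 as the reagent yield φ, target at the stop per equivalent of reagent charged. Cedar has ρ = 0.600, so this reckoning gives cedar 48.4%, though φ was read at 20 °C and cedar runs at 25 °C.

For alder the same rule gives 101%, and there it stops working: ρ = 1.25, above the border. The violet run lies on that side too, at ρ = 1.40, where φ gives 113% against the 93.4% read. This reckoning takes alder near the violet reading, with the caution that the violet run stood at 31 °C.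

The forecast differs. It holds that “the final conversion is set by the total catalytic "dose"”, and it gives alder 84% and cedar 55%, with alder as the winner. Its cedar value stands higher than the budget's, and its alder value lower than the violet reading.

The simulation gives alder 93.2% and cedar 49.3%, so alder wins.

    free catalyst → spent catalyst (k = 0.00108 min⁻¹, Ea = 105 kJ mol⁻¹)
    second substrate + reagent + free catalyst → free catalyst + second product (k = 16.3 L² mol⁻² min⁻¹, Ea = 42.0 kJ mol⁻¹)
    starting material + reagent + free catalyst → free catalyst + target (k = 9.60 L² mol⁻² min⁻¹, Ea = 58.0 kJ mol⁻¹)
    free catalyst + added ligand ⇌ idle complex, settled at all times (K = 460 L mol⁻¹, ΔH = −22.0 kJ mol⁻¹)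
    (constants at 25 °C)

Cedar, reckoned at 48.4% from φ, ends with 1.9% of its reagent and 32% of its second substrate. Alder ends with 23% of its reagent and 1.1% of its second substrate. The neighbouring flask is alder with 0.620 equiv of reagent, so ρ = 0.310, and φ gives it 25.0%. That flask holds 24.2% of target, with 0.29% of its reagent remaining.

The earlier runs and the new flask are calculated with constants of no real substance.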